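All runs are calculated for an exercise, noise included.

Target is what you want from these flasks, and you asked me for a quick number: how much stands after 20 min as the substrate charge climbs from larch to ash.

| setting | grey | red | larch | cedar | maple | elm | ash |
|---|---|---|---|---|---|---|---|
| substrate | 0.0074 M | 0.13 M | 0.0060 M | 0.012 M | 0.025 M | 0.050 M | 0.10 M |
| partner | 0.055 M | 0.055 M | 0.0550 M | 0.0550 M | 0.0550 M | 0.0550 M | 0.0550 M |
| capture agent | 0.015 M | 0.015 M | 0.0150 M | 0.0150 M | 0.0150 M | 0.0150 M | 0.0150 M |
| remark | run made earlier | run made earlier |  |  |  |  |  |
| time |  |  | 20 min | 20 min | 20 min | 20 min | 20 min |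

| run | time / min | target / % | substrate / % |
|---|---|---|---|
| grey | 2.00 | 7.2 | 37.9 |
| grey | 4.00 | 19.5 | 25.6 |
| grey | 6.00 | 28.2 | 18.1 |
| grey | 8.00 | 34.9 | 13.1 |
| grey | 10.0 | 38.2 | 10.5 |
| red | 0.833 | 1.4 | 57.0 |
| red | 1.50 | 3.6 | 44.8 |
| red | 3.00 | 9.7 | 35.7 |
| red | 5.00 | 13.3 | 31.4 |
| red | 10.0 | 19.0 | 29.3 |

(standard deviation of a reading: 0.3 percentage points)

- "hardly changes" means that all values lie within two and a half points (for a concentration: within two and a half percent of the largest)

* [target] at the end for larch, cedar, maple, elm, ash, in this order
* how the row runs (hardly changes / falls all the way / rises, then falls / rises all the way / falls, then rises)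

Partner and capture agent are charged alike in grey and red, so start from the large part of the answer: at constant percent yield, target would go in step with the charge. You then need to compute only the correction, and the two runs give it from their target readings at 10.0 min:

droop = ln(38.2% / 19.0%) / ln(0.13 M / 0.0074 M) = 0.244

I call this the yield droop, the fall in ln(percent yield) per unit rise in ln(substrate charge) at one time, with partner and capture agent held fixed. This value is a reading from the two runs. While the droop stays constant, target goes as the charge to the power one minus the droop, which is 0.756. That power is above zero, so I expect the row to rise all the way. Carrying the reading from 10.0 min over to 20 min, my reckoning for ash over larch is: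

[target] in ash / [target] in larch = (0.10 M / 0.0060 M)^0.756 = 8.40

Your forecast gives 0.0028 M, 0.0049 M, 0.009 M, 0.0155 M and 0.027 M, with the shape "rises all the way", and it says: “Percent yield falls, but absolute target still rises with charge.” Its ratio of 9.64 is larger than mine. Starting from its larch value, I would put ash at 0.0235 M, not 0.027 M.

The flasks give 0.00295 M, 0.00584 M, 0.0117 M, 0.0207 M and 0.0275 M, so the row rises all the way. At elm the forecast lies below the flask.

    substrate + partner ⇌ intermediate A (K = 51.0 /M, k = 0.0370 /M/s)
    substrate ⇌ intermediate B (K = 1.10, k = 0.0130 /s)
    partner + intermediate A ⇌ intermediate C (K = 12.0 /M, k = 0.00160 /M/s)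
    partner + intermediate B → intermediate D (k = 0.0890 /M/s)
    intermediate C ⇌ intermediate E (K = 2.20, k = 9.80 × 10⁻⁴ /s)
    intermediate D ⇌ target (K = 2.80, k = 0.0160 /s)
    capture agent + intermediate D → trapped intermediate (k = 0.0160 /M/s)

At 20 min, the droop from larch to ash is 0.207, below the 0.244 I read at 10.0 min, but it is uneven: 0.0346 from larch to maple, and 0.329 at elm, from its local order of 0.67. In larch, the forward step from intermediate D to target has a half-life of 0.72 min, shorter than the 48 min for capture agent, as charged, taking intermediate D to trapped intermediate. In percent of the substrate charged, larch holds target, the kinetic product, at 49.2% against 4.16% trapped intermediate after 20.0 min, and at 38.4% against 44.3% after 200 min.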